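Everything rests on cutting pyrrole ring B out of the pentacycle, back to a 3-bromo-7,8-dihydropyrido[1,2-a]indol-9(6H)-one. Ring A is a bare benzene whose adjacent carbons C7b and C11a carry C7a and N12 of ring B, which is the bonding pattern of the two ends of benzyne. In one operation benzyne is captured by the sulfonamide N–H of the ketone tosylhydrazone (N12–C11a) and BF3·OEt2 then drives a Fischer-type [3,3] shift and ring closure (C7a–C7b, N12–C12a), giving the N-tosyl 6,7-dihydro pentacycle. The precursor is that tosylhydrazone, whose C=N carbon has a single enolisable CH2 neighbour; it comes from N-alkylation and Dieckmann closure, and detosylation, C6–C7 dehydrogenation and C13 oxalylation finish the target.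

Key step: step 4

Remark: locants are those of 12H-pyrido[1,2-a:3,4-b']diindole for the pentacycles (ring A = benzene C7b–C11a, ring B = pyrrole of N12, ring C = six-membered ring holding N5, C6 and C7) and of pyrido[1,2-a]indole for the tricycles, whose C8, C9, C9a and C10 become C7a, C12a, C12b and C13; the target has no stereocentre, and the C=N bonds of 7, 9 and F1 are drawn E (hydrazine nitrogen anti to C9a) as the expected isomers, although either geometry would react alike.

Step 1
Reactants: 1 methyl 6-bromo-1H-indole-2-carboxylate; 2 methyl 4-bromobutanoate
Product: 3 methyl 6-bromo-1-(4-methoxy-4-oxobutyl)-1H-indole-2-carboxylate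
Conditions: K2CO3, DMF, 60 °C
Reagents that add atoms: none
Why: SN2 N-alkylation of an indole, in which the 2-ester makes the N–H acidic enough for K2CO3 and leaves nitrogen as the only nucleophilic site for the primary bromide; the methyl ester of 2 is chosen so that both ester groups of 3 are alike and cannot scramble in the next step.

Step 2
Reactants: 3 methyl 6-bromo-1-(4-methoxy-4-oxobutyl)-1H-indole-2-carboxylate
Product: 5 tricyclic ketone 3-bromo-7,8-dihydropyrido[1,2-a]indol-9(6H)-one, via β-keto ester 4 (not isolated)
Conditions: KOtBu, THF, 0 °C to rt; then 6 M HCl, AcOH, 100 °C (THF distilled off)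
Reagents that add atoms: none
Why: Dieckmann condensation, in which only the chain ester has α-hydrogens so its enolate can only close the six-membered ring onto the indole-2-ester (driven by formation of the stabilised enolate of 4), followed by acid hydrolysis and decarboxylation of the β-keto ester, which also removes the racemic C8 centre of 4.

Step 3
Reactants: 5 tricyclic ketone 3-bromo-7,8-dihydropyrido[1,2-a]indol-9(6H)-one; 6 4-methylbenzenesulfonohydrazide (tosylhydrazide)
Product: 7 (E)-N'-(3-bromo-7,8-dihydropyrido[1,2-a]indol-9(6H)-ylidene)-4-methylbenzenesulfonohydrazide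
Conditions: EtOH, AcOH (cat.), 80 °C
Reagents that add atoms: none
Why: Acid-catalysed condensation of a ketone with a sulfonyl hydrazide, expected to be pulled to completion by crystallisation of the hydrazone from the alcohol; the E geometry expected on steric grounds is of no consequence for the next step.

Step 4
Reactants: 7 (E)-N'-(3-bromo-7,8-dihydropyrido[1,2-a]indol-9(6H)-ylidene)-4-methylbenzenesulfonohydrazide; 8 2-(trimethylsilyl)phenyl trifluoromethanesulfonate
Product: 10 N-tosyl dihydro pentacycle 3-bromo-12-tosyl-7,12-dihydro-6H-pyrido[1,2-a:3,4-b']diindole, via N-phenyl-N-tosylhydrazone 9 (not isolated)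
Conditions: CsF, MeCN, rt; then BF3·OEt2, 80 °C
Reagents that add atoms: none
Why: Fluoride removes the silyl group of 8 and triflate departs to give benzyne, which is trapped by the deprotonated sulfonamide nitrogen of 7 (N12–C11a) and protonated at the neighbouring aryl carbon to give 9; BF3·OEt2 then promotes tautomerisation to the ene-hydrazine (double bond between the later C12a and C7a), a [3,3] sigmatropic shift that joins C7a to the ortho carbon C7b as the N–N bond breaks, rearomatisation of ring A, addition of the sulfonamide nitrogen to the C12a=NH group and loss of ammonia. The closest known reaction type is the aryne version of the Fischer indole synthesis, in which N-tosylhydrazones of enolisable ketones are N-arylated by arynes under fluoride and rearranged by a Lewis acid to N-tosylindoles, and classical Fischer indolisations of ketones attached to C2 of an indole show that this ketone class tolerates the rearrangement. Ring B closes in a 5-exo-trig mode, N12 adding to the exocyclic C12a=N bond once the pericyclic step has fixed the C7a–C7b bond, and expulsion of NH3 makes the closure irreversible by aromatisation. No stereocentre is created. The step needs N-arylation in preference to C-arylation or ene reaction at the indole C10–H of 7 (the later C13) and a single direction of ene-hydrazine formation: the sulfonamide N–H is the only acidic site and its anion the best nucleophile present while C10 is deactivated by conjugation with the C=N bond, the hydrazone carbon has only the C8 methylene to enolise towards because its other neighbour is the aromatic C9a, and the symmetry of benzyne leaves no choice of orientation in either bond formation. Running the arylation at room temperature should hold back Bamford–Stevens fragmentation of the hydrazone anion, and the C–Br bond is inert to fluoride, benzyne and BF3·OEt2.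

Step 5
Reactants: 10 N-tosyl dihydro pentacycle 3-bromo-12-tosyl-7,12-dihydro-6H-pyrido[1,2-a:3,4-b']diindole
Product: 11 dihydro pentacycle 3-bromo-7,12-dihydro-6H-pyrido[1,2-a:3,4-b']diindole
Conditions: Cs2CO3, THF/MeOH, 60 °C
Reagents that add atoms: none
Why: Nucleophilic desulfonylation of an N-sulfonylindole, methoxide attacking sulfur and the 2-(indol-2-yl)indolide leaving, under conditions that touch neither the aryl bromide nor the N-alkylindole.

Step 6
Reactants: 11 dihydro pentacycle 3-bromo-7,12-dihydro-6H-pyrido[1,2-a:3,4-b']diindole
Product: 12 aromatic pentacycle 3-bromo-12H-pyrido[1,2-a:3,4-b']diindole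
Conditions: DDQ (1 equiv), 1,4-dioxane, rt
Reagents that add atoms: none
Why: Quinone dehydrogenation, in which hydride is taken from C7 (the α-position of the C3 substituent of the N12–H indole, stabilised as a 3-alkylideneindoleninium ion) and a proton is then lost from C6 to give the fully conjugated ring C; a metal-free oxidant leaves the C–Br bond alone.

Step 7
Reactants: 12 aromatic pentacycle 3-bromo-12H-pyrido[1,2-a:3,4-b']diindole
Product: 14 methyl 2-(3-bromo-12H-pyrido[1,2-a:3,4-b']diindol-13-yl)-2-oxoacetate, via glyoxylyl chloride 13 (not isolated)
Conditions: (COCl)2, THF, 0 °C; then MeOH, 0 °C to rt; NaHCO3 work-up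
Reagents that add atoms: oxalyl chloride, ClC(=O)C(Cl)=O; methanol, CO
Why: Friedel–Crafts-type acylation without Lewis acid at C13, the enamine-like β-carbon of N5 and the most nucleophilic position of the ring system, followed by methanolysis of the acid chloride; the N12–H is far less reactive and should end up hydrogen-bonded to the new ketone.

Compound list
1 | methyl 6-bromo-1H-indole-2-carboxylate | COC(=O)c1cc2ccc(Br)cc2[nH]1 | starting material
2 | methyl 4-bromobutanoate | COC(=O)CCCBr | starting material
3 | methyl 6-bromo-1-(4-methoxy-4-oxobutyl)-1H-indole-2-carboxylate | COC(=O)CCCn1c(C(=O)OC)cc2ccc(Br)cc21 | intermediate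
4 | methyl 3-bromo-9-oxo-6,7,8,9-tetrahydropyrido[1,2-a]indole-8-carboxylate (racemic at C8, in equilibrium with its enol) | COC(=O)C1CCn2c(cc3ccc(Br)cc32)C1=O | intermediate (not isolated)
5 | 3-bromo-7,8-dihydropyrido[1,2-a]indol-9(6H)-one | O=C1CCCn2c1cc1ccc(Br)cc12 | intermediate
6 | 4-methylbenzenesulfonohydrazide (tosylhydrazide) | Cc1ccc(cc1)S(=O)(=O)NN | starting material
7 | (E)-N'-(3-bromo-7,8-dihydropyrido[1,2-a]indol-9(6H)-ylidene)-4-methylbenzenesulfonohydrazide | Cc1ccc(cc1)S(=O)(=O)N/N=C1\CCCn2c1cc1ccc(Br)cc12 | intermediate
8 | 2-(trimethylsilyl)phenyl trifluoromethanesulfonate | C[Si](C)(C)c1ccccc1OS(=O)(=O)C(F)(F)F | starting material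
9 | (E)-N'-(3-bromo-7,8-dihydropyrido[1,2-a]indol-9(6H)-ylidene)-4-methyl-N-phenylbenzenesulfonohydrazide | Cc1ccc(cc1)S(=O)(=O)N(c1ccccc1)/N=C1\CCCn2c1cc1ccc(Br)cc12 | intermediate (not isolated)
10 | 3-bromo-12-tosyl-7,12-dihydro-6H-pyrido[1,2-a:3,4-b']diindole | Cc1ccc(cc1)S(=O)(=O)n1c2ccccc2c2CCn3c(cc4ccc(Br)cc43)c21 | intermediate
11 | 3-bromo-7,12-dihydro-6H-pyrido[1,2-a:3,4-b']diindole | Brc1ccc2cc3-c4[nH]c5ccccc5c4CCn3c2c1 | intermediate
12 | 3-bromo-12H-pyrido[1,2-a:3,4-b']diindole | Brc1ccc2cc3c4[nH]c5ccccc5c4ccn3c2c1 | intermediate
13 | 2-(3-bromo-12H-pyrido[1,2-a:3,4-b']diindol-13-yl)-2-oxoacetyl chloride | ClC(=O)C(=O)c1c2ccc(Br)cc2n2ccc3c4ccccc4[nH]c3c12 | intermediate (not isolated)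
14 | methyl 2-(3-bromo-12H-pyrido[1,2-a:3,4-b']diindol-13-yl)-2-oxoacetate | COC(=O)C(=O)c1c2ccc(Br)cc2n2ccc3c4ccccc4[nH]c3c12 | target

Total step count: 7. Longest linear sequence: 7 steps (1 to 14).

Steps most likely to fail

Step 4. The aryne may be diverted, either by C-arylation or ene reaction at the electron-rich indole carbon C10 or because the hydrazone anion fragments to a diazo compound before it is arylated. Alternatively the electron-poor N-sulfonyl ene-hydrazine, conjugated with the indole, may resist the sigmatropic shift, so that hydrolysis back to the ketone wins. The fallback sets out from ketone 5 and buys the aryl–nitrogen bond ready-made: condensation with phenylhydrazine (EtOH, AcOH cat., 80 °C) should give the phenylhydrazone (E)-3-bromo-9-(2-phenylhydrazinylidene)-6,7,8,9-tetrahydropyrido[1,2-a]indole F1. A classical Fischer indolisation (ZnCl2, AcOH, 100 °C) should then take it, with loss of ammonia, directly to the N–H dihydro pentacycle 11, where the route is rejoined. Steps 3 to 5 and the sulfonyl group are then not needed.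

Step 6. The product is more electron-rich than its precursor, so it may be oxidised further or attacked by the quinone at C13, and traces of water may divert the C7 cation to oxygenated material. The fallback sets out from 10 and dehydrogenates before the sulfonyl group is taken off. DDQ in 1,4-dioxane at 100 °C should give 3-bromo-12-tosyl-12H-pyrido[1,2-a:3,4-b']diindole F2, in which the sulfonyl group lowers the electron density of ring B and guards the product against over-oxidation. Cs2CO3 in THF/MeOH at 60 °C then releases 12, where the route is rejoined.

Step 7. The HCl liberated may protonate unreacted 12 at C13, giving an aromatic pyridinium-type cation that no longer reacts with the acyl chloride, so that conversion stalls; N12 may also be acylated, or the electron-rich heteroarene may degrade. The fallback sets out from 11 and acylates before ring C is aromatised, when C13 is an ordinary N-alkylindole β-carbon. (COCl)2 in THF at 0 °C should give 2-(3-bromo-7,12-dihydro-6H-pyrido[1,2-a:3,4-b']diindol-13-yl)-2-oxoacetyl chloride F3, which methanol converts without isolation into methyl 2-(3-bromo-7,12-dihydro-6H-pyrido[1,2-a:3,4-b']diindol-13-yl)-2-oxoacetate F4. DDQ in 1,4-dioxane then dehydrogenates C6–C7, the acyl group now protecting C13 from the oxidant, and delivers the target 14, where the route ends.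

Further compounds
F1 | step 4 | (E)-3-bromo-9-(2-phenylhydrazinylidene)-6,7,8,9-tetrahydropyrido[1,2-a]indole | c1ccccc1N/N=C1\CCCn2c1cc1ccc(Br)cc12
F2 | step 6 | 3-bromo-12-tosyl-12H-pyrido[1,2-a:3,4-b']diindole | Cc1ccc(cc1)S(=O)(=O)n1c2ccccc2c2ccn3c(cc4ccc(Br)cc43)c21
F3 | step 7 | 2-(3-bromo-7,12-dihydro-6H-pyrido[1,2-a:3,4-b']diindol-13-yl)-2-oxoacetyl chloride | ClC(=O)C(=O)c1c2ccc(Br)cc2n2CCc3c4ccccc4[nH]c3-c12
F4 | step 7 | methyl 2-(3-bromo-7,12-dihydro-6H-pyrido[1,2-a:3,4-b']diindol-13-yl)-2-oxoacetate | COC(=O)C(=O)c1c2ccc(Br)cc2n2CCc3c4ccccc4[nH]c3-c12
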